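## The problem

Compound **40** (CNP0121153.1) is numbered here as follows. The eight-membered carbocycle runs C1 (methyl, 4-methylpent-3-enyl), C2 (prenyl), C3, C4 (prenyl), C10 (ketone), C7 (prenyl), C8 (ketone), C9 (2-methylpropanoyl, carbonyl carbon C11). A lactone bridge C4–C5(=O)–O6–C7 makes C4, C10 and C7 part of a furan-2,4-dione as well.

The bicycle can exist only if C3 and C8 stand cis on the furandione, so the two quaternary bridgeheads C4 and C7 must be set relative to each other before the carbocycle is closed. C7 can direct C4 across the five-membered ring. The chain pair C1 (quaternary) and C2 (tertiary) lies too far from the furandione to be controlled by it or to control it, so it needs its own absolute control. C9 lies between two ketones and will take the thermodynamically preferred configuration.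

Four trisubstituted alkenes rule out ozone, peracids, hydrogenation, halonium reagents in excess and strong aqueous acid. The furandione with quaternary C4 is a β-keto lactone that cannot enolise and opens by retro-Claisen attack of hard nucleophiles.

The enabling feature is the triad C8(=O)–C9–C11(=O). It is a 1,3-diketone, the open form of an isoxazole whose C3–C4 bond is C8–C9. A C8 nitrile oxide adding to a C9≡C11 alkyne therefore makes the last ring bond and places the C11 oxygen in one event.

## Retrosynthesis

**Unmasking.** The two ketones of **40** are traced to the N–O and C=N bonds of isoxazole **38** through enaminone **39**. Carrying a free β-diketone with an acidic C9–H through a medium-ring closure would invite enolisation and O-reactivity; the aromatic mask avoids both. The forward steps must cleave N–O without reducing alkenes (Mo(CO)6) and hydrolyse under weak acid.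

**Key cut.** C8–C9 and O–C11 of **38** are cut together, giving aldoxime **35** via nitrile oxide **37**. Cutting C3–C4 or O6–C7 instead would each remove one ring but leave the isobutyryl group to be attached later at a neopentyl position. This cut removes the carbocycle and the heterocycle at once and leaves a monocyclic furandione with an open arm. The forward reaction needs a nitrile oxide made in the presence of four alkenes and a preference for the alkyne.

**C8 oxidation level.** Oxime **35** comes from aldehyde **34**, alcohol **33** and silyl ether **32**. An acetal at C8 was considered and rejected. Flanked by an acyloxy and an acyl group, it would need acid strong enough to hydrate the prenyl groups. A silyl ether is removed by buffered fluoride and oxidised under neutral conditions.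

**C4–prenyl bond.** **32** is cut to tetronic acid **30** and prenyl acetate **31**. The reverse order (prenyl first, arm last) is not possible because C3 is a β-branched primary carbon next to a quaternary centre and will not undergo SN2 with a stabilised enolate. The forward allylation must give C- rather than O-alkylation and must enter anti to the C8 group; for this reason C8 carries the bulky tert-butyldiphenylsilyloxy group.

**Tetronate ring and fragment union.** **30** is opened at C4–C10 (Dieckmann) to diester **29**, which comes from enoate **28** by 1,4-reduction. The C3=C4 bond of **28** is cut (Horner–Wadsworth–Emmons) into aldehyde **16** and phosphonate **27**. This joins two fragments of similar size through a carbonyl olefination rather than an alkylation at hindered C3.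

**C7 fragment.** **27** is the phosphonoacetate of hydroxy ester **24**. The C7 prenyl chain of **24** is cut to glycidic ester **22** and Grignard reagent **23**; **22** comes from acid **21** and epoxy alcohol **19**. The asymmetric epoxidation of allylic alcohol **18**, made from symmetric diol **17**, sets C7 with a predictable sense. An enolate route to this centre would place an alkoxy leaving group β to the enolate.

**C2.** Aldehyde **16** comes from alcohol **15** and imide **14**; the C2–prenyl bond is cut to imide **12** and prenyl bromide **13** (Evans alkylation). The neighbouring option, joining a prenylacetic enolate to a tertiary propargylic cation, would form C1–C2 in one step but cannot distinguish methyl from the homoprenyl chain at C1.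

**C1.** **12** comes from acid **9** and auxiliary **10**; **9** from alcohol **7** and enyne **5**. The C1–C9 bond of **5** is cut to geranyl phosphate **2** and 3-methylbut-1-yne **3** (via alane **4**), and **2** comes from geraniol **1**. The copper-catalysed SN2′ alkynylation sets quaternary C1 by catalyst control and brings the isopropyl alkyne intact. The alternative of alkylating a terminal acetylide with a secondary halide would fail by elimination.

## Roads not taken

**Alternative 1:** Cyclopentenone template. The C1–methyl and C2–prenyl bonds are cut on a five-membered ring. In the forward step Cu(OTf)2 with a chiral phosphoramidite adds AlMe3 to 3-(4-methylpent-3-enyl)cyclopent-2-enone **A1**, and the enolate is trapped with prenyl bromide **13** to give cyclopentanone **A2**. Its ring carbons map onto C3, C2, C1, C9 and C8.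
- Merits: one catalytic step sets both chain stereocentres, where the chosen route spends steps 2 to 6. In step economy for C1/C2 this road is better.
- Weak points: the relative configuration at C2 rests on the enolate distinguishing methyl from a primary chain on the adjacent quaternary carbon. Aluminium enolates react sluggishly with **13**. The C3–C8 ring bond must later be cut oxidatively in the presence of trisubstituted alkenes, leaving C3 at the carboxyl level. Neither ring of the target is formed.
- Comparison: the chosen plan sets C1 and C2 by two independent, strong control elements, and its key step closes both remaining rings with C8 and C11 already at the ketone level.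

**Alternative 2:** Palladium allylation closing the carbocycle. The C3–C4 bond is cut. In the forward step Pd2(dba)3 with 1,2-bis(diphenylphosphino)ethane (zerovalent palladium) ionises a 2-substituted allyl carbonate, and the tetronate carbon C4 attacks a terminus of the symmetric π-allyl unit to give bicycle **A3**.
- Merits: the quaternary C4 is formed cis to C8 by the ring closure itself. This is better than the substrate-controlled prenylation of step 18 in the chosen route. The soft tetronate is a good nucleophile for this chemistry.
- Weak points: **A3** has an exocyclic methylene at C2 and no substituent at C9. The C2 stereocentre and its prenyl group must be made afterwards on the bicycle with uncertain facial control. The isobutyryl group must be attached by C-acylation at a methylene next to quaternary C1. O-Alkylation to a larger ring competes.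
- Comparison: the chosen plan brings C2 and the complete C8–C9–C11 unit into the ring closure. It also uses the closure as a filter, since the wrong C4 epimer cannot cyclise.

**Alternative 3:** Iodide-mediated anodic lactonisation. The O6–C7 bond is cut. In the forward step hypoiodite, regenerated at a graphite anode from catalytic n-Bu4NI, activates the C7 enol of a cyclooctanedione, and the C4 carboxylate closes the lactone to give **A4**.
- Merits: catalytic and mild, and the bridging lactone can only form cis, so C4/C7 is secured, again better than step 18.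
- Weak points: the eight-membered carbocycle, the hardest ring, must exist before the key step. Electrophilic iodine and the anode compete for four electron-rich alkenes, and the C4 carboxylate is placed for iodolactonisation onto its own prenyl group. **A4** still lacks the isobutyryl group.
- Comparison: the chosen plan makes the medium ring in the key step and uses no halonium reagent beyond one equivalent of N-chlorosuccinimide consumed by the oxime.

Key step: step 22

Remark: C9 lies between two carbonyl groups and is taken to equilibrate; the (9R) epimer of the diketo form is assumed to be the thermodynamically preferred one.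

## Route

Step 1
Reactants: 1 geraniol
Product: 2 geranyl diethyl phosphate
Conditions: ClP(O)(OEt)2, pyridine, CH2Cl2, 0 °C
Reagents that add atoms: diethyl chlorophosphate, CCOP(=O)(Cl)OCC
Why: Phosphorylation of a primary allylic alcohol; the phosphate is the leaving group for the copper-catalysed substitution and is used without purification.

Step 2
Reactants: 2 geranyl diethyl phosphate; 3 3-methylbut-1-yne
Product: 5 (R)-3,7-dimethyl-3-(3-methylbut-1-yn-1-yl)octa-1,6-diene, via diisobutyl(3-methylbut-1-yn-1-yl)aluminium 4 (not isolated)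
Conditions: 3, i-Bu2AlH, Et3N (5 mol %), hexanes/THF, 22 °C; then 2, CuCl2·2H2O (2 mol %), chiral sulfonate-bearing imidazolinium salt (NHC precursor, 1 mol %), THF, −30 to 22 °C
Reagents that add atoms: none
Why: Copper-catalysed enantioselective allylic substitution (SN2′): the alkynyl group is delivered to the γ-carbon of the E-trisubstituted phosphate, and the chiral NHC–copper complex selects the alkene face and so sets quaternary C1 (ligand enantiomer chosen to give the R centre). The isopropyl alkyne arrives intact.

Step 3
Reactants: 5 (R)-3,7-dimethyl-3-(3-methylbut-1-yn-1-yl)octa-1,6-diene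
Product: 7 (R)-3,7-dimethyl-3-(3-methylbut-1-yn-1-yl)oct-6-en-1-ol, via B-alkyl-9-borabicyclo[3.3.1]nonane 6 (not isolated)
Conditions: 9-BBN, THF, 0 °C to rt; then NaOH, H2O2, 0 °C
Reagents that add atoms: hydrogen peroxide, OO
Why: Hydroboration–oxidation; 9-BBN adds anti-Markovnikov to the monosubstituted vinyl group far faster than to the trisubstituted alkene or the hindered internal alkyne.

Step 4
Reactants: 7 (R)-3,7-dimethyl-3-(3-methylbut-1-yn-1-yl)oct-6-en-1-ol
Product: 9 (R)-3,7-dimethyl-3-(3-methylbut-1-yn-1-yl)oct-6-enoic acid, via aldehyde 8 (not isolated)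
Conditions: TEMPO (cat.), PhI(OAc)2, MeCN/H2O, rt
Reagents that add atoms: water, O
Why: Oxoammonium oxidation of the primary alcohol through the aldehyde hydrate to the acid; the trisubstituted alkene and the alkyne are not attacked.

Step 5
Reactants: 9 (R)-3,7-dimethyl-3-(3-methylbut-1-yn-1-yl)oct-6-enoic acid; 10 (R)-4-benzyl-1,3-oxazolidin-2-one
Product: 12 (R)-4-benzyl-3-[(R)-3,7-dimethyl-3-(3-methylbut-1-yn-1-yl)oct-6-enoyl]-1,3-oxazolidin-2-one, via mixed pivalic anhydride 11 (not isolated)
Conditions: t-BuCOCl, Et3N, THF, −20 °C; then 10, LiCl, rt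
Reagents that add atoms: none
Why: N-Acylation of the oxazolidinone through the mixed anhydride; attack occurs at the less hindered of the two carbonyl groups, and no acid is generated that could add to the alkene.

Step 6
Reactants: 12 (R)-4-benzyl-3-[(R)-3,7-dimethyl-3-(3-methylbut-1-yn-1-yl)oct-6-enoyl]-1,3-oxazolidin-2-one; 13 prenyl bromide
Product: 14 (R)-4-benzyl-3-[(2R,3R)-3,7-dimethyl-3-(3-methylbut-1-yn-1-yl)-2-(3-methylbut-2-en-1-yl)oct-6-enoyl]-1,3-oxazolidin-2-one
Conditions: NaN(SiMe3)2, THF, −78 °C; then 13, −78 to −40 °C
Reagents that add atoms: none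
Why: Evans alkylation: the chelated Z-enolate is alkylated on the face opposite the benzyl group, which sets C2. Reagent control is expected to override the adjacent quaternary centre, and the allylic bromide is reactive enough for this hindered enolate.

Step 7
Reactants: 14 (R)-4-benzyl-3-[(2R,3R)-3,7-dimethyl-3-(3-methylbut-1-yn-1-yl)-2-(3-methylbut-2-en-1-yl)oct-6-enoyl]-1,3-oxazolidin-2-one
Product: 15 (2R,3R)-3,7-dimethyl-3-(3-methylbut-1-yn-1-yl)-2-(3-methylbut-2-en-1-yl)oct-6-en-1-ol
Conditions: LiBH4, MeOH (1 equiv), Et2O, 0 °C to rt
Reagents that add atoms: none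
Why: Reductive removal of the auxiliary by exocyclic acyl cleavage gives the primary alcohol without touching C2; the auxiliary is recovered.

Step 8
Reactants: 15 (2R,3R)-3,7-dimethyl-3-(3-methylbut-1-yn-1-yl)-2-(3-methylbut-2-en-1-yl)oct-6-en-1-ol
Product: 16 (2R,3R)-3,7-dimethyl-3-(3-methylbut-1-yn-1-yl)-2-(3-methylbut-2-en-1-yl)oct-6-enal
Conditions: Dess–Martin periodinane, NaHCO3, CH2Cl2, 0 °C to rt
Reagents that add atoms: none
Why: Dess–Martin oxidation under buffered conditions; the α-branched aldehyde is used at once so that C2 does not epimerise.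

Step 9
Reactants: 17 2-methylidenepropane-1,3-diol
Product: 18 2-({[tert-butyl(diphenyl)silyl]oxy}methyl)prop-2-en-1-ol
Conditions: NaH (1.0 equiv), THF, 0 °C; then t-BuPh2SiCl
Reagents that add atoms: tert-butyl(chloro)diphenylsilane, CC(C)(C)[Si](Cl)(c1ccccc1)c1ccccc1
Why: Monosilylation of a symmetric diol through its mono-sodium alkoxide; the bulky silyl group is chosen because it later shields one face of the tetronate.

Step 10
Reactants: 18 2-({[tert-butyl(diphenyl)silyl]oxy}methyl)prop-2-en-1-ol
Product: 19 (S)-[2-({[tert-butyl(diphenyl)silyl]oxy}methyl)oxiran-2-yl]methanol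
Conditions: Ti(Oi-Pr)4 (cat.), L-(+)-diethyl tartrate (cat.), t-BuOOH, 4 Å MS, CH2Cl2, −20 °C
Reagents that add atoms: tert-butyl hydroperoxide, CC(C)(C)OO
Why: Sharpless asymmetric epoxidation of a 1,1-disubstituted allylic alcohol; L-(+)-tartrate delivers oxygen to the face that gives the (S)-epoxide. The epoxide carbon becomes C7 and the oxygen O6.

Step 11
Reactants: 19 (S)-[2-({[tert-butyl(diphenyl)silyl]oxy}methyl)oxiran-2-yl]methanol
Product: 21 (S)-2-({[tert-butyl(diphenyl)silyl]oxy}methyl)oxirane-2-carboxylic acid, via epoxy aldehyde 20 (not isolated)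
Conditions: TEMPO (cat.), PhI(OAc)2, MeCN/H2O, 0 °C to rt
Reagents that add atoms: water, O
Why: Oxoammonium oxidation of the primary alcohol to the acid; the electron-poor epoxide and the silyl ether tolerate the weakly acidic medium, and no alkene is present at this stage.

Step 12
Reactants: 21 (S)-2-({[tert-butyl(diphenyl)silyl]oxy}methyl)oxirane-2-carboxylic acid
Product: 22 methyl (S)-2-({[tert-butyl(diphenyl)silyl]oxy}methyl)oxirane-2-carboxylate
Conditions: MeI, K2CO3, DMF, rt
Reagents that add atoms: iodomethane, CI
Why: Carboxylate O-alkylation (SN2 on iodomethane) under mild base leaves the epoxide intact.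

Step 13
Reactants: 22 methyl (S)-2-({[tert-butyl(diphenyl)silyl]oxy}methyl)oxirane-2-carboxylate; 23 (2-methylprop-1-en-1-yl)magnesium bromide
Product: 24 methyl (S)-2-({[tert-butyl(diphenyl)silyl]oxy}methyl)-2-hydroxy-5-methylhex-4-enoate
Conditions: 23, CuI (20 mol %), THF, −40 °C; then aq. NH4Cl
Reagents that add atoms: none
Why: Copper-catalysed Grignard opening of a glycidic ester at its unsubstituted β-carbon (SN2), faster than addition to the ester at low temperature. The C7–O bond is not broken, so the configuration from step 10 is kept and the new chain is the C7 prenyl group.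

Step 14
Reactants: 24 methyl (S)-2-({[tert-butyl(diphenyl)silyl]oxy}methyl)-2-hydroxy-5-methylhex-4-enoate; 25 (diethoxyphosphoryl)acetic acid
Product: 27 methyl (S)-2-({[tert-butyl(diphenyl)silyl]oxy}methyl)-2-{[(diethoxyphosphoryl)acetyl]oxy}-5-methylhex-4-enoate, via (diethoxyphosphoryl)ketene 26 (not isolated)
Conditions: DCC, DMAP (cat.), CH2Cl2, 0 °C to rt
Reagents that add atoms: none
Why: Carbodiimide-mediated esterification of a phosphonoacetic acid proceeds through the phosphoryl ketene, which acylates even hindered tertiary alcohols.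

Step 15
Reactants: 16 (2R,3R)-3,7-dimethyl-3-(3-methylbut-1-yn-1-yl)-2-(3-methylbut-2-en-1-yl)oct-6-enal; 27 methyl (S)-2-({[tert-butyl(diphenyl)silyl]oxy}methyl)-2-{[(diethoxyphosphoryl)acetyl]oxy}-5-methylhex-4-enoate
Product: 28 E-enoate (C3=C4) joining arm and hydroxy ester
Conditions: LiCl, DBU, MeCN, 0 °C to rt
Reagents that add atoms: none
Why: Horner–Wadsworth–Emmons olefination under Masamune–Roush conditions gives the E-enoate and joins the two fragments; the mild base spares the α-stereocentre of 16.

Step 16
Reactants: 28 E-enoate
Product: 29 saturated diester (C3–C4 single bond)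
Conditions: [(Ph3P)CuH]6 (5 mol %), PhMe2SiH, t-BuOH, toluene, rt
Reagents that add atoms: none
Why: Copper hydride 1,4-reduction of the enoate; isolated trisubstituted alkenes and the hindered internal alkyne are not hydrometallated, and t-BuOH protonates the copper enolate before it can react further.

Step 17
Reactants: 29 saturated diester
Product: 30 3-substituted tetronic acid
Conditions: LiN(SiMe3)2 (2.2 equiv), THF, −78 to 0 °C; then 1 M HCl
Reagents that add atoms: none
Why: Dieckmann condensation: the ester enolate at C4 attacks the methyl ester on C7 (5-exo-trig), and formation of the acidic tetronate salt drives the reaction. C7 bears no hydrogen and cannot epimerise.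

Step 18
Reactants: 30 3-substituted tetronic acid; 31 prenyl acetate
Product: 32 (3R,5S)-3,3,5,5-tetrasubstituted furan-2,4-dione silyl ether
Conditions: Pd(PPh3)4 (5 mol %), Et3N, THF, rt
Reagents that add atoms: none
Why: Tsuji–Trost allylation: the soft tetronate attacks the less substituted terminus of the 1,1-dimethylallyl palladium complex, and O-allylation is reversible under the catalyst. Quaternary C4 is set by 1,3-induction from C7: the electrophile enters anti to the silyloxymethyl group, the larger C7 substituent, as known for γ-silyloxymethyl butyrolactone enolates.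

Step 19
Reactants: 32 furan-2,4-dione silyl ether
Product: 33 C8 primary alcohol
Conditions: HF·pyridine, pyridine, THF, 0 °C to rt
Reagents that add atoms: none
Why: Fluoride desilylation under buffered, non-basic conditions avoids retro-aldol loss of C8 and retro-Claisen opening of the furandione.

Step 20
Reactants: 33 C8 primary alcohol
Product: 34 C8 aldehyde
Conditions: Dess–Martin periodinane, NaHCO3, CH2Cl2, 0 °C to rt
Reagents that add atoms: none
Why: Dess–Martin oxidation of a neopentyl primary alcohol; the aldehyde sits on quaternary C7 and cannot enolise.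

Step 21
Reactants: 34 C8 aldehyde
Product: 35 C8 (E)-aldoxime
Conditions: NH2OH·HCl (1.05 equiv), pyridine, EtOH, 0 °C to rt
Reagents that add atoms: hydroxylamine hydrochloride, NO.Cl
Why: Oxime condensation: the aldehyde is far more electrophilic than the C10 ketone, which is flanked by two quaternary carbons. One equivalent at low temperature limits attack on the lactone.

Step 22
Reactants: 35 C8 (E)-aldoxime
Product: 38 isoxazole-fused bicycle, via hydroximoyl chloride 36 (not isolated), via nitrile oxide 37 (not isolated)
Conditions: NCS (1.0 equiv), pyridine (cat.), CHCl3, 0 °C to rt; then slow addition to Et3N in toluene (about 1 mM), 80 °C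
Reagents that add atoms: none
Why: NCS chlorinates the aldoxime carbon to give 36, Et3N removes HCl to give nitrile oxide 37, and 37 adds across C9≡C11 in a concerted [3+2] (Huisgen) cycloaddition that forms C8–C9 and O–C11. The closest known reaction type is the intramolecular nitrile oxide–alkyne cycloaddition to ring-fused isoxazoles; an eight-membered closure is at the edge of what is documented, hence slow generation, high dilution and heating. The carbocycle closes in the fused mode (the tether joins the dipole carbon to the proximal alkyne carbon, so C8 and C9 both lie in the new eight-membered ring), and the isoxazole is formed by the cycloaddition itself, annulated on C8–C9. No stereocentre is created; the cis relation of C3 and C8 set in steps 10 and 18 is the precondition, and the C4 epimer cannot reach. Regiochemistry is fixed by the tether, since the reverse orientation would need a bridged isoxazole. Site selectivity is needed against four alkenes: the C7 prenyl group would give a four-membered ring, the C4 prenyl group is trans to C8, and the homoprenyl group would need a ten-membered ring. The C2 prenyl group can reach at the same ring size, and what favours the alkyne is its position on quaternary C1 in the chain (gem-dialkyl effect, one rotor fewer), its cylindrical π-system, and the low dipolarophilicity of trisubstituted alkenes. Dimerisation to the furoxan is slowed because the nitrile oxide sits on quaternary C7, and the aromatic product stores C8 and C11 at the ketone level without an acidic C9–H.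

Step 23
Reactants: 38 isoxazole-fused bicycle
Product: 39 bicyclic Z-enaminone
Conditions: Mo(CO)6, MeCN/H2O, 80 °C
Reagents that add atoms: none
Why: Mo(CO)6-mediated reductive cleavage of the isoxazole N–O bond gives the vinylogous amide; alkenes, ketone and lactone are not reduced.

Step 24
Reactants: 39 bicyclic Z-enaminone
Product: 40 CNP0121153.1
Conditions: AcOH/H2O/THF, 40 °C
Reagents that add atoms: water, O
Why: Hydrolysis of the vinylogous amide by weak aqueous acid (C-protonation, water addition, loss of ammonia) frees the 1,3-diketone without protonating the trisubstituted alkenes. C9, now between two carbonyl groups, equilibrates to the more stable epimer.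

## Compound list

1 | geraniol, (2E)-3,7-dimethylocta-2,6-dien-1-ol | CC(C)=CCC/C(C)=C/CO | starting material
2 | geranyl diethyl phosphate | CC(C)=CCC/C(C)=C/COP(=O)(OCC)OCC | intermediate
3 | 3-methylbut-1-yne | CC(C)C#C | starting material
4 | diisobutyl(3-methylbut-1-yn-1-yl)aluminium | CC(C)C[Al](CC(C)C)C#CC(C)C | intermediate
5 | (R)-3,7-dimethyl-3-(3-methylbut-1-yn-1-yl)octa-1,6-diene | CC(C)=CCC[C@](C#CC(C)C)(C)C=C | intermediate
6 | 9-[(S)-3,7-dimethyl-3-(3-methylbut-1-yn-1-yl)oct-6-en-1-yl]-9-borabicyclo[3.3.1]nonane | CC(C)=CCC[C@](C#CC(C)C)(C)CCB1C2CCCC1CCC2 | intermediate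
7 | (R)-3,7-dimethyl-3-(3-methylbut-1-yn-1-yl)oct-6-en-1-ol | CC(C)=CCC[C@](C#CC(C)C)(C)CCO | intermediate
8 | (R)-3,7-dimethyl-3-(3-methylbut-1-yn-1-yl)oct-6-enal | CC(C)=CCC[C@](C#CC(C)C)(C)CC=O | intermediate
9 | (R)-3,7-dimethyl-3-(3-methylbut-1-yn-1-yl)oct-6-enoic acid | CC(C)=CCC[C@](C#CC(C)C)(C)CC(=O)O | intermediate
10 | (R)-4-benzyl-1,3-oxazolidin-2-one | O=C1N[C@H](Cc2ccccc2)CO1 | starting material
11 | (R)-3,7-dimethyl-3-(3-methylbut-1-yn-1-yl)oct-6-enoic pivalic anhydride | CC(C)=CCC[C@](C#CC(C)C)(C)CC(=O)OC(=O)C(C)(C)C | intermediate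
12 | (R)-4-benzyl-3-[(R)-3,7-dimethyl-3-(3-methylbut-1-yn-1-yl)oct-6-enoyl]-1,3-oxazolidin-2-one | CC(C)=CCC[C@](C#CC(C)C)(C)CC(=O)N1[C@H](Cc2ccccc2)COC1=O | intermediate
13 | prenyl bromide, 1-bromo-3-methylbut-2-ene | CC(C)=CCBr | starting material
14 | (R)-4-benzyl-3-[(2R,3R)-3,7-dimethyl-3-(3-methylbut-1-yn-1-yl)-2-(3-methylbut-2-en-1-yl)oct-6-enoyl]-1,3-oxazolidin-2-one | CC(C)=CCC[C@](C#CC(C)C)(C)[C@@H](CC=C(C)C)C(=O)N1[C@H](Cc2ccccc2)COC1=O | intermediate
15 | (2R,3R)-3,7-dimethyl-3-(3-methylbut-1-yn-1-yl)-2-(3-methylbut-2-en-1-yl)oct-6-en-1-ol | CC(C)=CCC[C@](C#CC(C)C)(C)[C@@H](CC=C(C)C)CO | intermediate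
16 | (2R,3R)-3,7-dimethyl-3-(3-methylbut-1-yn-1-yl)-2-(3-methylbut-2-en-1-yl)oct-6-enal | CC(C)=CCC[C@](C#CC(C)C)(C)[C@@H](CC=C(C)C)C=O | intermediate
17 | 2-methylidenepropane-1,3-diol | C=C(CO)CO | starting material
18 | 2-({[tert-butyl(diphenyl)silyl]oxy}methyl)prop-2-en-1-ol | C=C(CO)CO[Si](c1ccccc1)(c1ccccc1)C(C)(C)C | intermediate
19 | (S)-[2-({[tert-butyl(diphenyl)silyl]oxy}methyl)oxiran-2-yl]methanol | OC[C@@]1(CO[Si](c2ccccc2)(c2ccccc2)C(C)(C)C)CO1 | intermediate
20 | (S)-2-({[tert-butyl(diphenyl)silyl]oxy}methyl)oxirane-2-carbaldehyde | O=C[C@@]1(CO[Si](c2ccccc2)(c2ccccc2)C(C)(C)C)CO1 | intermediate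
21 | (S)-2-({[tert-butyl(diphenyl)silyl]oxy}methyl)oxirane-2-carboxylic acid | OC(=O)[C@@]1(CO[Si](c2ccccc2)(c2ccccc2)C(C)(C)C)CO1 | intermediate
22 | methyl (S)-2-({[tert-butyl(diphenyl)silyl]oxy}methyl)oxirane-2-carboxylate | COC(=O)[C@@]1(CO[Si](c2ccccc2)(c2ccccc2)C(C)(C)C)CO1 | intermediate
23 | (2-methylprop-1-en-1-yl)magnesium bromide | CC(C)=C[Mg]Br | starting material
24 | methyl (S)-2-({[tert-butyl(diphenyl)silyl]oxy}methyl)-2-hydroxy-5-methylhex-4-enoate | O[C@@](CC=C(C)C)(CO[Si](c1ccccc1)(c1ccccc1)C(C)(C)C)C(=O)OC | intermediate
25 | (diethoxyphosphoryl)acetic acid | CCOP(=O)(OCC)CC(=O)O | starting material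
26 | (diethoxyphosphoryl)ketene, diethyl (2-oxoethenyl)phosphonate | CCOP(=O)(OCC)C=C=O | intermediate
27 | methyl (S)-2-({[tert-butyl(diphenyl)silyl]oxy}methyl)-2-{[(diethoxyphosphoryl)acetyl]oxy}-5-methylhex-4-enoate | CCOP(=O)(OCC)CC(=O)O[C@@](CC=C(C)C)(CO[Si](c1ccccc1)(c1ccccc1)C(C)(C)C)C(=O)OC | intermediate
28 | methyl (2S)-2-({[tert-butyl(diphenyl)silyl]oxy}methyl)-2-{[(2E,4S,5R)-5,9-dimethyl-5-(3-methylbut-1-yn-1-yl)-4-(3-methylbut-2-en-1-yl)deca-2,8-dienoyl]oxy}-5-methylhex-4-enoate | CC(C)=CCC[C@](C#CC(C)C)(C)[C@@H](CC=C(C)C)/C=C/C(=O)O[C@@](CC=C(C)C)(CO[Si](c1ccccc1)(c1ccccc1)C(C)(C)C)C(=O)OC | intermediate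
29 | methyl (2S)-2-({[tert-butyl(diphenyl)silyl]oxy}methyl)-2-{[(4R,5R)-5,9-dimethyl-5-(3-methylbut-1-yn-1-yl)-4-(3-methylbut-2-en-1-yl)dec-8-enoyl]oxy}-5-methylhex-4-enoate | CC(C)=CCC[C@](C#CC(C)C)(C)[C@@H](CC=C(C)C)CCC(=O)O[C@@](CC=C(C)C)(CO[Si](c1ccccc1)(c1ccccc1)C(C)(C)C)C(=O)OC | intermediate
30 | (5S)-5-({[tert-butyl(diphenyl)silyl]oxy}methyl)-3-[(2S,3R)-3,7-dimethyl-3-(3-methylbut-1-yn-1-yl)-2-(3-methylbut-2-en-1-yl)oct-6-en-1-yl]-4-hydroxy-5-(3-methylbut-2-en-1-yl)furan-2(5H)-one | CC(C)=CCC[C@](C#CC(C)C)(C)[C@@H](CC=C(C)C)CC1=C(O)[C@](CC=C(C)C)(CO[Si](c2ccccc2)(c2ccccc2)C(C)(C)C)OC1=O | intermediate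
31 | prenyl acetate, 3-methylbut-2-en-1-yl acetate | CC(C)=CCOC(C)=O | starting material
32 | (3R,5S)-5-({[tert-butyl(diphenyl)silyl]oxy}methyl)-3-[(2S,3R)-3,7-dimethyl-3-(3-methylbut-1-yn-1-yl)-2-(3-methylbut-2-en-1-yl)oct-6-en-1-yl]-3,5-bis(3-methylbut-2-en-1-yl)furan-2,4(3H,5H)-dione | CC(C)=CCC[C@](C#CC(C)C)(C)[C@@H](CC=C(C)C)C[C@@]1(CC=C(C)C)C(=O)O[C@@](CC=C(C)C)(CO[Si](c2ccccc2)(c2ccccc2)C(C)(C)C)C1=O | intermediate
33 | (3R,5S)-3-[(2S,3R)-3,7-dimethyl-3-(3-methylbut-1-yn-1-yl)-2-(3-methylbut-2-en-1-yl)oct-6-en-1-yl]-5-(hydroxymethyl)-3,5-bis(3-methylbut-2-en-1-yl)furan-2,4(3H,5H)-dione | CC(C)=CCC[C@](C#CC(C)C)(C)[C@@H](CC=C(C)C)C[C@@]1(CC=C(C)C)C(=O)O[C@@](CC=C(C)C)(CO)C1=O | intermediate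
34 | (2S,4R)-4-[(2S,3R)-3,7-dimethyl-3-(3-methylbut-1-yn-1-yl)-2-(3-methylbut-2-en-1-yl)oct-6-en-1-yl]-2,4-bis(3-methylbut-2-en-1-yl)-3,5-dioxooxolane-2-carbaldehyde | CC(C)=CCC[C@](C#CC(C)C)(C)[C@@H](CC=C(C)C)C[C@@]1(CC=C(C)C)C(=O)O[C@@](CC=C(C)C)(C=O)C1=O | intermediate
35 | (3R,5S)-3-[(2S,3R)-3,7-dimethyl-3-(3-methylbut-1-yn-1-yl)-2-(3-methylbut-2-en-1-yl)oct-6-en-1-yl]-5-[(E)-(hydroxyimino)methyl]-3,5-bis(3-methylbut-2-en-1-yl)furan-2,4(3H,5H)-dione | CC(C)=CCC[C@](C#CC(C)C)(C)[C@@H](CC=C(C)C)C[C@@]1(CC=C(C)C)C(=O)O[C@@](CC=C(C)C)(/C=N/O)C1=O | intermediate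
36 | hydroximoyl chloride of 35 (C8 carries Cl and =N–OH; all stereocentres as in 35) | CC(C)=CCC[C@](C#CC(C)C)(C)[C@@H](CC=C(C)C)C[C@@]1(CC=C(C)C)C(=O)O[C@@](CC=C(C)C)(C(Cl)=NO)C1=O | intermediate
37 | nitrile oxide of 35 (C8≡N–O on C7; all stereocentres as in 35) | CC(C)=CCC[C@](C#CC(C)C)(C)[C@@H](CC=C(C)C)C[C@@]1(CC=C(C)C)C(=O)O[C@@](CC=C(C)C)(C#[N+][O-])C1=O | intermediate
38 | isoxazole-fused bicycle, (1R,2S,4R,7S) in the numbering of the text: carbocycle C1–C2–C3–C4–C10–C7–C8–C9 bridged by lactone C4–C5(=O)–O6–C7 and fused at C8–C9 to an isoxazole (C8 = isoxazole C3, C9 = C4, C11 = C5 with isopropyl); C10 ketone; methyl and 4-methylpent-3-enyl on C1; prenyl on C2, C4 and C7 | CC(C)=CCC[C@]1(C)[C@@H](CC=C(C)C)C[C@@]2(CC=C(C)C)C(=O)O[C@@](CC=C(C)C)(c3noc(C(C)C)c31)C2=O | intermediate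
39 | bicyclic enaminone, (1R,2S,4R,7S): as 38 with the N–O bond cleaved; C8 bears NH2, C8=C9 is Z, C9 bears the 2-methylpropanoyl group | CC(C)=CCC[C@]1(C)[C@@H](CC=C(C)C)C[C@@]2(CC=C(C)C)C(=O)O[C@@](CC=C(C)C)(/C(N)=C1/C(=O)C(C)C)C2=O | intermediate
40 | CNP0121153.1, (1R,2S,4R,7S,9R)-diketone: C8 and C10 ketones, 2-methylpropanoyl on C9, lactone bridge C4–C5(=O)–O6–C7 | CC(C)=CCC[C@]1(C)[C@@H](CC=C(C)C)C[C@@]2(CC=C(C)C)C(=O)O[C@@](CC=C(C)C)(C(=O)[C@H]1C(=O)C(C)C)C2=O | target

## Step count and least certain steps

Total: 24 steps. Longest linear sequence: 18 steps (steps 1–8, then 15–24). The C7 branch (steps 9–14) has 6 steps.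

**Step 22 (key step).** What may go wrong:
- interception of the nitrile oxide by the C2 prenyl alkene, which can form a ring of the same size;
- dimerisation to the furoxan if the strained closure is slow;
- allylic chlorination of the trisubstituted alkenes during oxime chlorination.

Fallback: the C8–C9 bond is made by an aldol addition instead of a cycloaddition. Setting out from aldehyde 34, hydration of the alkyne with (Ph3P)AuNTf2 in wet dioxane (water adds at C11, the carbon remote from quaternary C1) gives the keto aldehyde F1. Soft enolisation toward the C9 methylene with TiCl4 and i-Pr2NEt and intramolecular aldol addition to the C8 aldehyde gives the β-hydroxy ketone F2. Dess–Martin oxidation of F2 gives the 1,3-diketone and rejoins the route at 40.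

**Step 2.** What may go wrong: insufficient discrimination of the alkene faces of a phosphate whose γ-carbon bears two alkyl groups, and leakage to the linear SN2 product. Fallback: C1 is then secured by separation on the auxiliary that the route already uses, rather than by catalyst control. Acid 9 of low enantiomeric purity contains its (S)-enantiomer F3. Acylation of 10 as in step 5 converts F3 into the epimeric imide F4, and prenylation as in step 6 gives the (2R,3S)-diastereomer F5 beside 14. F5 differs from 14 in the relative configuration of adjacent stereocentres and is removed by chromatography or crystallisation. The route is rejoined at 14.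

**Step 15.** What may go wrong:
- premature intramolecular Claisen condensation of the phosphonate anion onto the neighbouring methyl ester;
- slow olefination of the hindered α-branched aldehyde;
- epimerisation at C2 of 16.

Fallback: the arm is attached to a preformed tetronic acid by reductive alkylation. Setting out from hydroxy ester 24, acetylation (Ac2O, DMAP, Et3N) gives the acetate F6, and Dieckmann condensation with LiN(SiMe3)2 gives the 3-unsubstituted tetronic acid F7. Three-component reductive alkylation of F7 with aldehyde 16 and Hantzsch ester under L-proline catalysis (Knoevenagel condensation, then hydride transfer) rejoins the route at 30 and replaces steps 14 to 17.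

**Step 18.** What may go wrong:
- poor facial selectivity, because both C7 substituents are attached through a methylene group;
- O-allylation;
- attack at the tertiary allyl terminus.

Fallback: the facial choice is moved from the substrate to the catalyst. Tetronic acid 30 and prenyl acetate 31 are combined under Pd2(dba)3 (zerovalent palladium) with a C2-symmetric diphosphine derived from trans-1,2-diaminocyclohexane and 2-(diphenylphosphino)benzoic acid, as known for cyclic β-keto esters. The ligand enantiomer is chosen to reinforce attack anti to the silyloxymethyl group, and the product is again 32. Any remaining C4 epimer cannot undergo step 22 and is removed there at the latest.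

## Further compounds

F1 | step 22 | keto aldehyde: 34 with the C9≡C11 alkyne hydrated to C9H2–C11(=O)–isopropyl | CC(C)=CCC[C@](CC(=O)C(C)C)(C)[C@@H](CC=C(C)C)C[C@@]1(CC=C(C)C)C(=O)O[C@@](CC=C(C)C)(C=O)C1=O
F2 | step 22 | bicyclic β-hydroxy ketone: 40 with C8 as a secondary alcohol (C8 and C9 configurations not defined) | CC(C)=CCC[C@]1(C)[C@@H](CC=C(C)C)C[C@@]2(CC=C(C)C)C(=O)O[C@@](CC=C(C)C)(C(O)C1C(=O)C(C)C)C2=O
F3 | step 2 | (S)-3,7-dimethyl-3-(3-methylbut-1-yn-1-yl)oct-6-enoic acid | CC(C)=CCC[C@@](C#CC(C)C)(C)CC(=O)O
F4 | step 2 | (R)-4-benzyl-3-[(S)-3,7-dimethyl-3-(3-methylbut-1-yn-1-yl)oct-6-enoyl]-1,3-oxazolidin-2-one | CC(C)=CCC[C@@](C#CC(C)C)(C)CC(=O)N1[C@H](Cc2ccccc2)COC1=O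
F5 | step 2 | (R)-4-benzyl-3-[(2R,3S)-3,7-dimethyl-3-(3-methylbut-1-yn-1-yl)-2-(3-methylbut-2-en-1-yl)oct-6-enoyl]-1,3-oxazolidin-2-one | CC(C)=CCC[C@@](C#CC(C)C)(C)[C@@H](CC=C(C)C)C(=O)N1[C@H](Cc2ccccc2)COC1=O
F6 | step 15 | methyl (S)-2-acetoxy-2-({[tert-butyl(diphenyl)silyl]oxy}methyl)-5-methylhex-4-enoate | CC(=O)O[C@@](CC=C(C)C)(CO[Si](c1ccccc1)(c1ccccc1)C(C)(C)C)C(=O)OC
F7 | step 15 | (5S)-5-({[tert-butyl(diphenyl)silyl]oxy}methyl)-4-hydroxy-5-(3-methylbut-2-en-1-yl)furan-2(5H)-one | OC1=CC(=O)O[C@@]1(CC=C(C)C)CO[Si](c2ccccc2)(c2ccccc2)C(C)(C)C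
F0 | step 18 | none | none
A1 | alternative 1 | 3-(4-methylpent-3-en-1-yl)cyclopent-2-en-1-one | CC(C)=CCCC1=CC(=O)CC1
A2 | alternative 1 | 3-methyl-2-(3-methylbut-2-en-1-yl)-3-(4-methylpent-3-en-1-yl)cyclopentan-1-one, configured as C1 and C2 of the target | CC(C)=CCC[C@]1(C)[C@@H](CC=C(C)C)C(=O)CC1
A3 | alternative 2 | bicyclic furandione with exocyclic methylene at C2 and unsubstituted C9 | CC(C)=CCC[C@]1(C)C(=C)C[C@@]2(CC=C(C)C)C(=O)O[C@@](CC=C(C)C)(C(=O)C1)C2=O
A4 | alternative 3 | bicyclic furandione lacking the 2-methylpropanoyl group at C9 | CC(C)=CCC[C@]1(C)[C@@H](CC=C(C)C)C[C@@]2(CC=C(C)C)C(=O)O[C@@](CC=C(C)C)(C(=O)C1)C2=O
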